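**Retrosynthetic overview**
1. Key and last disconnection: the C–O bond between an ortho-oxygen of the trihydroxybenzoyl ring and flavan C-8. Oxidative dearomatisation of the free biflavonoid closes the chromanone ring and unveils the dienone.
2. Dihydrofuran ring: the O7–CH(Ar) bond (C–O) and the C8–C(OH) bond are cut together. This leads back to (−)-epiafzelechin and a racemic 3-bromo-1,2-dione, joined by a catalyst-controlled interrupted Feist–Bénary annulation.
3. (−)-Epiafzelechin comes from kaempferol by benzylation, C4 deoxygenation to the 4H-chromene, and asymmetric cis-hydrogenation with hydrogenolysis.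
4. The bromodione comes from phloretin by benzylation, α-hydroxylation, and oxidation with bromination.
5. Ring order: pyran ring (skeleton from kaempferol, stereocentres by hydrogenation), then dihydrofuran, then chromanone with dienone.

Assumption: the SMILES is read as 2R,3R (epiafzelechin type) in the pyran ring; flavan locants are used for 1–5 and 11, and furo[2,3-h]chromene locants for 12–14 (O7 = flavan O-7, C8 = aryl-bearing CH, C9 = carbinol carbon, C9a = flavan C-8).

**Step 1**
Reactants: 1 kaempferol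
Product: 2 3,5,7,4'-tetra-O-benzylkaempferol
Conditions: BnBr (6 equiv), K2CO3 (8 equiv), DMF, 80 °C, 24 h
Reagents that add atoms: benzyl bromide, BrCc1ccccc1
Why: Exhaustive Williamson etherification, in which excess reagent and heat also alkylate the hydrogen-bonded 5-OH; no stereocentre is involved.

**Step 2**
Reactants: 2 3,5,7,4'-tetra-O-benzylkaempferol
Product: 3 3,5,7-tris(benzyloxy)-2-[4-(benzyloxy)phenyl]-4H-chromene
Conditions: LiAlH4 (3 equiv), MTBE, 55 °C, 2 h; H2O/aq NaOH quench; crystallise from EtOAc–heptane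
Reagents that add atoms: none
Why: Flavone-to-flav-2-ene hydride reduction: 1,2-addition gives the C4 aluminate, which ionises to the 3-benzyloxyflavylium ion and takes a second hydride at C4, so C=O becomes CH2 with the C2=C3 enol ether kept, the benzyl ethers are inert, and the minor 2H-isomer is removed by crystallisation.

**Step 3**
Reactants: 3 3,5,7-tris(benzyloxy)-2-[4-(benzyloxy)phenyl]-4H-chromene
Product: 5 (−)-epiafzelechin, via tetra-O-benzyl-epiafzelechin 4 (not isolated)
Conditions: [Ir(cod)(P,N)][B(C6H3(CF3)2)4] (2 mol %; P,N = (S)-8-(di-tert-butylphosphinooxy)-2-phenyl-5,6,7,8-tetrahydroquinoline), H2 (80 bar), CH2Cl2, 25 °C, 24 h; solvent switch to THF–MeOH, Pd(OH)2/C, H2 (1 atm), 25 °C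
Reagents that add atoms: none
Why: Proposed new method: a cationic iridium P,N-dihydride adds H2 suprafacially to one face of the tetrasubstituted C2=C3 enediol diether, so C2 and C3 are created together and necessarily cis, with the face chosen by the 2-aryl group lying in the open quadrant of the ligand as for 2-aryl-4H-chromenes (the ligand antipode is the switch if the sense is opposite), and the non-coordinating borate anion in dry CH2Cl2 spares the acid-sensitive enol ether; the closest known reaction types are the iridium-catalysed asymmetric hydrogenation of trisubstituted 2-aryl-4H-chromenes and of unfunctionalised tetrasubstituted olefins, not yet shown for a 3-alkoxy tetrasubstituted flavene, and the following Pd(OH)2/C hydrogenolysis is routine.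

**Step 4**
Reactants: 6 phloretin
Product: 7 tetra-O-benzylphloretin
Conditions: BnBr (6 equiv), K2CO3 (8 equiv), DMF, 70 °C, 18 h
Reagents that add atoms: benzyl bromide, BrCc1ccccc1
Why: Williamson etherification, in which the acyl group damps C-alkylation of the phloroglucinol ring and all four phenols are masked for the later basic steps.

**Step 5**
Reactants: 7 tetra-O-benzylphloretin
Product: 8 rac-3-[4-(benzyloxy)phenyl]-2-hydroxy-1-[2,4,6-tris(benzyloxy)phenyl]propan-1-one
Conditions: KN(SiMe3)2 (1.2 equiv), THF, −78 °C; 2-(phenylsulfonyl)-3-phenyloxaziridine (1.3 equiv), −78 °C; aq NH4Cl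
Reagents that add atoms: 2-(phenylsulfonyl)-3-phenyloxaziridine, O=S(=O)(c1ccccc1)N1OC1c1ccccc1
Why: Davis enolate hydroxylation: the ketone has only one enolisable side, and the new carbinol centre is racemic on purpose because it is oxidised away in the next step.

**Step 6**
Reactants: 8 rac-3-[4-(benzyloxy)phenyl]-2-hydroxy-1-[2,4,6-tris(benzyloxy)phenyl]propan-1-one
Product: 10 rac-3-bromo-3-[4-(benzyloxy)phenyl]-1-[2,4,6-tris(benzyloxy)phenyl]propane-1,2-dione, via 1,2-dione 9 (not isolated)
Conditions: Dess–Martin periodinane (1.2 equiv), CH2Cl2, 23 °C, 1 h; then NBS (1.0 equiv), 0 °C, 20 min; filter through Celite and a short neutral SiO2 pad, use crude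
Reagents that add atoms: N-bromosuccinimide, O=C1CCC(=O)N1Br
Why: Dess–Martin oxidation of the α-ketol gives the strongly enolised benzyl diketone, whose enol carbon is brominated by NBS far faster than any ring position (α-bromination of an enolisable ketone); the bromide centre is racemic and labile.

**Step 7**
Reactants: 5 (−)-epiafzelechin; 10 rac-3-bromo-3-[4-(benzyloxy)phenyl]-1-[2,4,6-tris(benzyloxy)phenyl]propane-1,2-dione
Product: 12 [(2R,3R,8R,9R)-8-[4-(benzyloxy)phenyl]-3,5,9-trihydroxy-2-(4-hydroxyphenyl)-3,4,8,9-tetrahydro-2H-furo[2,3-h]chromen-9-yl][2,4,6-tris(benzyloxy)phenyl]methanone, via bromohydrin adduct 11 (not isolated)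
Conditions: 9-amino-9-deoxy-epi-quinidine 3,5-bis(trifluoromethyl)phenyl squaramide (10 mol %), NaHCO3 (2 equiv), THF–CH2Cl2 1:1, 0.05 M, −30 to 0 °C; Et3N-deactivated SiO2 (removes the C-6 regioisomer)
Reagents that add atoms: none
Why: Proposed new method: the squaramide N–H bonds bind the vicinal dione of 10 while the quinuclidine hydrogen-bonds the 7-OH of 5, so the most nucleophilic ring-A carbon (C-8) adds reversibly to one face of the central, most electrophilic carbonyl and fixes the carbinol centre C9, after which the 7-phenoxide displaces bromide in a 5-exo-tet SN2 closure (O7–C8 bond); because 10 racemises through its enol and the addition is reversible, only the bromohydrin 11 that can place the 8-aryl group anti to the bulky aroyl group in the closure is drained (Curtin–Hammett), which gives the 8-aryl/9-OH cis relationship, and the pseudo-enantiomeric quinine catalyst is the switch if the facial sense is opposite; the closest known reaction types are the cinchona-catalysed asymmetric interrupted Feist–Bénary reaction of cyclic 1,3-diketones with bromo-α-ketoesters and the organocatalytic ortho-hydroxyalkylation of electron-rich phenols with activated ketones, neither shown for a free flavan-3-ol or for a 3-bromo-1,2-dione.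

**Step 8**
Reactants: 12 [(2R,3R,8R,9R)-8-[4-(benzyloxy)phenyl]-3,5,9-trihydroxy-2-(4-hydroxyphenyl)-3,4,8,9-tetrahydro-2H-furo[2,3-h]chromen-9-yl][2,4,6-tris(benzyloxy)phenyl]methanone
Product: 13 [(2R,3R,8R,9R)-3,5,9-trihydroxy-2,8-bis(4-hydroxyphenyl)-3,4,8,9-tetrahydro-2H-furo[2,3-h]chromen-9-yl](2,4,6-trihydroxyphenyl)methanone
Conditions: H2 (1 atm), Pd(OH)2/C, THF–MeOH 1:1, 23 °C, 2 h; filter under Ar, use at once
Reagents that add atoms: none
Why: Neutral hydrogenolysis of aryl benzyl ethers: the cyclic benzylic C–O bonds, the tertiary carbinol and the hydrogen-bonded aryl ketone survive at 1 atm as in flavan-3-ol endgames, and no stereocentre is touched.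

**Step 9**
Reactants: 13 [(2R,3R,8R,9R)-3,5,9-trihydroxy-2,8-bis(4-hydroxyphenyl)-3,4,8,9-tetrahydro-2H-furo[2,3-h]chromen-9-yl](2,4,6-trihydroxyphenyl)methanone
Product: 14 target CNP0170480.4
Conditions: PhI(OAc)2 (1.0 equiv), (CF3)2CHOH–MeCN 1:4, −20 °C, 20 min
Reagents that add atoms: none
Why: Key C–O bond by phenolic oxidative dearomatisation with a trivalent iodine reagent (the two-electron counterpart of grisan-type phenol coupling): the pentasubstituted 5-OH ring is by far the most electron-rich phenol, its para carbon C9a becomes electrophilic and is captured through a six-membered transition state by either of the two equivalent ortho-OH groups of the aroyl ring, and because that oxygen is tethered through the carbonyl on C9 it can only reach the face of C9a cis to the carbonyl, which sets C9a as R.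

**Compound list**
1 | kaempferol | O=c1c(O)c(-c2ccc(O)cc2)oc2cc(O)cc(O)c12 | starting material
2 | 3,5,7,4'-tetra-O-benzylkaempferol | O=c1c(OCc2ccccc2)c(-c2ccc(OCc3ccccc3)cc2)oc2cc(OCc3ccccc3)cc(OCc3ccccc3)c12 | intermediate
3 | 3,5,7-tris(benzyloxy)-2-[4-(benzyloxy)phenyl]-4H-chromene | C1c2c(OCc3ccccc3)cc(OCc3ccccc3)cc2OC(c2ccc(OCc3ccccc3)cc2)=C1OCc1ccccc1 | intermediate
4 | (2R,3R)-3,5,7-tris(benzyloxy)-2-[4-(benzyloxy)phenyl]chromane (tetra-O-benzyl-epiafzelechin) | C(c1ccccc1)Oc1cc(OCc2ccccc2)c2C[C@@H](OCc3ccccc3)[C@@H](c3ccc(OCc4ccccc4)cc3)Oc2c1 | intermediate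
5 | (−)-epiafzelechin, (2R,3R)-2-(4-hydroxyphenyl)chromane-3,5,7-triol | Oc1cc(O)c2C[C@@H](O)[C@@H](c3ccc(O)cc3)Oc2c1 | intermediate
6 | phloretin | O=C(CCc1ccc(O)cc1)c1c(O)cc(O)cc1O | starting material
7 | tetra-O-benzylphloretin, 3-[4-(benzyloxy)phenyl]-1-[2,4,6-tris(benzyloxy)phenyl]propan-1-one | O=C(CCc1ccc(OCc2ccccc2)cc1)c1c(OCc2ccccc2)cc(OCc2ccccc2)cc1OCc1ccccc1 | intermediate
8 | rac-3-[4-(benzyloxy)phenyl]-2-hydroxy-1-[2,4,6-tris(benzyloxy)phenyl]propan-1-one | O=C(C(O)Cc1ccc(OCc2ccccc2)cc1)c1c(OCc2ccccc2)cc(OCc2ccccc2)cc1OCc1ccccc1 | intermediate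
9 | 3-[4-(benzyloxy)phenyl]-1-[2,4,6-tris(benzyloxy)phenyl]propane-1,2-dione | O=C(C(=O)Cc1ccc(OCc2ccccc2)cc1)c1c(OCc2ccccc2)cc(OCc2ccccc2)cc1OCc1ccccc1 | intermediate
10 | rac-3-bromo-3-[4-(benzyloxy)phenyl]-1-[2,4,6-tris(benzyloxy)phenyl]propane-1,2-dione | O=C(C(=O)C(Br)c1ccc(OCc2ccccc2)cc1)c1c(OCc2ccccc2)cc(OCc2ccccc2)cc1OCc1ccccc1 | intermediate
11 | (2S,3S)-3-bromo-3-[4-(benzyloxy)phenyl]-2-hydroxy-2-[(2R,3R)-3,5,7-trihydroxy-2-(4-hydroxyphenyl)chroman-8-yl]-1-[2,4,6-tris(benzyloxy)phenyl]propan-1-one | Oc1cc(O)c([C@](O)(C(=O)c3c(OCc4ccccc4)cc(OCc4ccccc4)cc3OCc3ccccc3)[C@@H](Br)c3ccc(OCc4ccccc4)cc3)c2c1C[C@@H](O)[C@@H](c1ccc(O)cc1)O2 | intermediate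
12 | [(2R,3R,8R,9R)-8-[4-(benzyloxy)phenyl]-3,5,9-trihydroxy-2-(4-hydroxyphenyl)-3,4,8,9-tetrahydro-2H-furo[2,3-h]chromen-9-yl][2,4,6-tris(benzyloxy)phenyl]methanone (8-aryl cis to 9-OH, trans to the aroyl group) | Oc1cc2O[C@H](c3ccc(OCc4ccccc4)cc3)[C@@](O)(C(=O)c3c(OCc4ccccc4)cc(OCc4ccccc4)cc3OCc3ccccc3)c2c2c1C[C@@H](O)[C@@H](c1ccc(O)cc1)O2 | intermediate
13 | [(2R,3R,8R,9R)-3,5,9-trihydroxy-2,8-bis(4-hydroxyphenyl)-3,4,8,9-tetrahydro-2H-furo[2,3-h]chromen-9-yl](2,4,6-trihydroxyphenyl)methanone | Oc1cc2O[C@H](c3ccc(O)cc3)[C@@](O)(C(=O)c3c(O)cc(O)cc3O)c2c2c1C[C@@H](O)[C@@H](c1ccc(O)cc1)O2 | intermediate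
14 | CNP0170480.4: 5-oxo dienone of 13 in which one ortho-oxygen of the aroyl ring is bonded to C9a (2R,3R,8R,9S,9aR; aryl-O on C9a cis to the carbonyl on C9, 9-OH cis to the 8-aryl group) | O=C1C=C2O[C@H](c3ccc(O)cc3)[C@@]3(O)C(=O)c4c(O)cc(O)cc4O[C@@]23C2=C1C[C@@H](O)[C@@H](c1ccc(O)cc1)O2 | target

**Step count**
Total steps: 9. Longest linear sequence: 6 (steps 1, 2, 3, 7, 8, 9; the branch 4, 5, 6, 7, 8, 9 is equally long).

**Three steps most likely to fail**

Step 3 (proposed new hydrogenation). The risks are low turnover on the tetrasubstituted, very electron-rich alkene, acid-induced isomerisation, and modest ee.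
- The fallback sets out from 3 and comes back at 5, replacing asymmetric catalysis by resolution.
- Heterogeneous hydrogenation of 3 (Pd/C, H2 5 bar, EtOAc–MeOH, 50 °C) saturates C2=C3 from one face and removes all benzyl groups. This cis-selective reduction is known for benzylated 3-alkoxyflavenes and gives racemic epiafzelechin F1.
- Preparative chiral HPLC on amylose tris(3,5-dimethylphenylcarbamate) then delivers 5.

Step 7 (proposed new annulation). The risks are attack at C-6, O-alkylation of other phenols, and insufficient facial control at C9.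
- The fallback sets out from 10 and comes back at 12, using a vicinal tricarbonyl instead of the bromide.
- Kornblum oxidation of 10 (DMSO, NaHCO3, 40 °C) gives 1-[4-(benzyloxy)phenyl]-3-[2,4,6-tris(benzyloxy)phenyl]propane-1,2,3-trione F2.
- F2 condenses with 5 in THF–AcOH at 23 °C. This is the phenol hydroxyalkylation and hemiketalisation known for ninhydrin and dehydroascorbic acid. It gives the 8-hydroxy hemiketal F3 together with its C9 epimer, which is removed by preparative HPLC.
- NaBH4 (THF–MeOH, −20 °C) reduces the ring-opened aryl ketone to the benzylic diol F4.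
- Catalytic PPTS (CH2Cl2, 0 °C) closes the O7–C8 bond through the 4-benzyloxybenzyl cation with the aryl group anti to the aroyl group, giving 12.

Step 9 (key dearomatisation on a fully free polyphenol). The risks are oxidation of other phenols, solvent capture, and dehydration of 13 to the benzofuran.
- The fallback sets out from 12 and comes back at 14. It dearomatises a partly protected substrate and debenzylates without hydrogen.
- MgBr2·OEt2 (toluene–Et2O, 50 °C) removes by chelation one benzyl group ortho to the carbonyl and gives the mono-debenzylated ketone F5.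
- PhI(OAc)2 in (CF3)2CHOH–MeCN at −20 °C closes the aryl O–C9a bond to the tri-O-benzyl dienone F6.
- BCl3 with pentamethylbenzene (CH2Cl2, −78 °C) cleaves the three remaining benzyl ethers without touching the dienone, giving 14.

**Further compounds**
F1 | step 3 | racemic epiafzelechin (1:1 mixture of the 2R,3R and 2S,3S forms) | Oc1cc(O)c2C[C@@H](O)[C@@H](c3ccc(O)cc3)Oc2c1.Oc1cc(O)c2C[C@H](O)[C@H](c3ccc(O)cc3)Oc2c1
F2 | step 7 | 1-[4-(benzyloxy)phenyl]-3-[2,4,6-tris(benzyloxy)phenyl]propane-1,2,3-trione | O=C(C(=O)C(=O)c1ccc(OCc2ccccc2)cc1)c1c(OCc2ccccc2)cc(OCc2ccccc2)cc1OCc1ccccc1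
F3 | step 7 | 8-hydroxy hemiketal analogue of 12 (C9 geometry as in 12, anomeric mixture at C8) | Oc1cc2OC(O)(c3ccc(OCc4ccccc4)cc3)[C@@](O)(C(=O)c3c(OCc4ccccc4)cc(OCc4ccccc4)cc3OCc3ccccc3)c2c2c1C[C@@H](O)[C@@H](c1ccc(O)cc1)O2
F4 | step 7 | benzylic diol, analogue of 11 with OH in place of Br (epimer mixture at the CH(OH) carbon) | Oc1cc(O)c([C@](O)(C(=O)c3c(OCc4ccccc4)cc(OCc4ccccc4)cc3OCc3ccccc3)C(O)c3ccc(OCc4ccccc4)cc3)c2c1C[C@@H](O)[C@@H](c1ccc(O)cc1)O2
F5 | step 9 | analogue of 12 with one ortho-benzyloxy group of the aroyl ring replaced by OH | Oc1cc2O[C@H](c3ccc(OCc4ccccc4)cc3)[C@@](O)(C(=O)c3c(O)cc(OCc4ccccc4)cc3OCc3ccccc3)c2c2c1C[C@@H](O)[C@@H](c1ccc(O)cc1)O2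
F6 | step 9 | tri-O-benzyl ether of 14 (benzyl on the 8-aryl phenol and on both chromanone phenols) | O=C1C=C2O[C@H](c3ccc(OCc4ccccc4)cc3)[C@@]3(O)C(=O)c4c(OCc5ccccc5)cc(OCc5ccccc5)cc4O[C@@]23C2=C1C[C@@H](O)[C@@H](c1ccc(O)cc1)O2
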